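**Convention used below:** atom labels C1–C15 are the germacranolide numbering of the target (lactone C6–O/C7, ester at C8, acetate at C9, CO2Me carbon C14 on C10). The target is (4R,5R,6S,7R,8S,9S) with a (2S,3S)-epoxy ester.

## Retrosynthetic overview

1. Target 28 ⇒ seco-triene 27 by ring-closing metathesis at C2=C3; the ten-membered ring is formed last.
2. 27 ⇒ alcohol 24 + epoxy acid 22: Mitsunobu esterification with inversion at C8, then silyl ether → acetate at C9.
3. 24 ⇒ bromobutenolide 9 (C3–C7, C11–C13, C15) + aldehyde 18 (C8–C10, C14, C1, C2) by zinc Barbier allylation (C7–C8 bond).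
4. 9 ⇒ enynol 1 (kinetic resolution, directed epoxidation, acrylate metathesis); 18 ⇒ keto ester 10 (asymmetric hydrogenation, aldol–elimination); 22 ⇒ angelic acid 19 (Sharpless epoxidation).
5. Ring order: C4–C5 oxirane (step 5), butenolide (step 7), side-chain oxirane (step 14, separate branch), ten-membered carbocycle (step 20).

## Route

**Bromobutenolide branch**

Step 1
Reactants: 1 (2E)-3-methylpent-2-en-4-yn-1-ol
Product: 2 (2E)-3-methylpenta-2,4-dien-1-ol
Conditions: H2 (1 atm), Pd/CaCO3 poisoned with Pb(OAc)2 (Lindlar catalyst), quinoline, EtOAc, rt, stopped after 1 equiv H2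
Reagents that add atoms: none
Why: Lindlar semi-hydrogenation takes the terminal alkyne only to the vinyl group and leaves the E trisubstituted alkene untouched.

Step 2
Reactants: 2 (2E)-3-methylpenta-2,4-dien-1-ol
Product: 3 (2E)-3-methylpenta-2,4-dienal
Conditions: MnO2 (excess), CH2Cl2, rt; solution used directly
Reagents that add atoms: none
Why: MnO2 oxidation is selective for the allylic alcohol and gives the enal without E/Z scrambling.

Step 3
Reactants: 3 (2E)-3-methylpenta-2,4-dienal
Product: 4 rac-(4E)-5-methylhepta-1,4,6-trien-3-ol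
Conditions: CH2=CHMgBr, THF, −78 °C; aq NH4Cl
Reagents that add atoms: vinylmagnesium bromide, C=C[Mg]Br
Why: Grignard 1,2-addition to the enal at low temperature gives the bis-allylic alcohol as a racemate, which is resolved in the next step.

Step 4
Reactants: 4 rac-(4E)-5-methylhepta-1,4,6-trien-3-ol
Product: 5 (3S,4E)-5-methylhepta-1,4,6-trien-3-ol
Conditions: Ti(OiPr)4, D-(−)-diisopropyl tartrate, t-BuOOH (0.6 equiv), 4 Å MS, CH2Cl2, −20 °C
Reagents that add atoms: none
Why: Sharpless kinetic resolution: with the D-(−)-tartrate the (R)-alcohol is epoxidised fast at its trisubstituted alkene, so the recovered (S)-alcohol carries the C6 configuration.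

Step 5
Reactants: 5 (3S,4E)-5-methylhepta-1,4,6-trien-3-ol
Product: 6 (1S)-1-[(2R,3R)-3-ethenyl-3-methyloxiran-2-yl]prop-2-en-1-ol
Conditions: mCPBA, NaHCO3, CH2Cl2, 0 °C
Reagents that add atoms: meta-chloroperbenzoic acid, OOC(=O)c1cccc(Cl)c1
Why: Hydroxyl-directed (Henbest) epoxidation of the most electron-rich alkene; A(1,3) strain with the methyl group cis to the carbinol makes it threo-selective, which sets C4 and C5 (R,R) from C6.

Step 6
Reactants: 6 (1S)-1-[(2R,3R)-3-ethenyl-3-methyloxiran-2-yl]prop-2-en-1-ol; 7 2-(bromomethyl)prop-2-enoic acid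
Product: 8 (1S)-1-[(2R,3R)-3-ethenyl-3-methyloxiran-2-yl]prop-2-en-1-yl 2-(bromomethyl)prop-2-enoate
Conditions: DIC, DMAP (5 mol %), CH2Cl2, −20 → 0 °C
Reagents that add atoms: none
Why: Carbodiimide (Steglich) esterification acylates the secondary alcohol with retention at C6 under conditions mild enough for the vinyl epoxide.

Step 7
Reactants: 8 (1S)-1-[(2R,3R)-3-ethenyl-3-methyloxiran-2-yl]prop-2-en-1-yl 2-(bromomethyl)prop-2-enoate
Product: 9 (5S)-3-(bromomethyl)-5-[(2R,3R)-3-ethenyl-3-methyloxiran-2-yl]furan-2(5H)-one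
Conditions: RuCl2(H2IMes)(=CH-C6H4-2-OiPr) (second-generation Hoveyda–Grubbs catalyst, 5 mol %), CH2Cl2 (5 mM), 40 °C
Reagents that add atoms: none
Why: Ring-closing metathesis of the acrylate with the carbinol vinyl group gives the butenolide; the epoxide vinyl group stays a spectator because a small ring cannot contain the trans-epoxide.

**Aldehyde branch**

Step 8
Reactants: 10 methyl 4,4-dimethoxy-3-oxobutanoate
Product: 11 methyl (3S)-3-hydroxy-4,4-dimethoxybutanoate
Conditions: H2 (50 atm), RuCl2[(R)-BINAP] (0.5 mol %), MeOH, 50 °C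
Reagents that add atoms: none
Why: Noyori asymmetric hydrogenation of the β-keto ester sets C9 by catalyst control, with the same facial sense as the (R)-BINAP route to (S)-4-chloro-3-hydroxybutanoate (label S because the acetal carbon outranks CH2CO2Me).

Step 9
Reactants: 11 methyl (3S)-3-hydroxy-4,4-dimethoxybutanoate
Product: 12 methyl (3S)-3-(tert-butyldimethylsilyloxy)-4,4-dimethoxybutanoate
Conditions: TBSCl, imidazole, DMF, rt
Reagents that add atoms: tert-butyldimethylsilyl chloride, CC(C)(C)[Si](C)(C)Cl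
Why: Standard silylation; the bulky, non-chelating silyl ether later steers Felkin–Anh addition in step 16.

Step 10
Reactants: 12 methyl (3S)-3-(tert-butyldimethylsilyloxy)-4,4-dimethoxybutanoate; 13 acrolein
Product: 15 methyl 2-[(1S)-1-(tert-butyldimethylsilyloxy)-2,2-dimethoxyethyl]-3-hydroxypent-4-enoate (diastereomer mixture), via lithium enolate 14 (not isolated)
Conditions: LiN(iPr)2 (LDA), THF, −78 °C, 20 min; then 13, −78 °C; aq NH4Cl
Reagents that add atoms: none
Why: Ester enolate aldol 1,2-addition to acrolein at −78 °C, where β-silyloxy elimination is slow; the two new stereocentres are removed in step 11.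

Step 11
Reactants: 15 methyl 2-[(1S)-1-(tert-butyldimethylsilyloxy)-2,2-dimethoxyethyl]-3-hydroxypent-4-enoate
Product: 17 methyl (2E)-2-[(1S)-1-(tert-butyldimethylsilyloxy)-2,2-dimethoxyethyl]penta-2,4-dienoate, via mesylate 16 (not isolated)
Conditions: MsCl, Et3N, CH2Cl2, 0 °C; then DBU, rt
Reagents that add atoms: none
Why: Mesylation and E1cB elimination give the conjugated dienoate; the isomer with the ester trans to the vinyl group (the C10=C1 geometry of the target) is the favoured trisubstituted alkene and minor Z isomer is removed by chromatography.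

Step 12
Reactants: 17 methyl (2E)-2-[(1S)-1-(tert-butyldimethylsilyloxy)-2,2-dimethoxyethyl]penta-2,4-dienoate
Product: 18 methyl (2E)-2-[(1S)-1-(tert-butyldimethylsilyloxy)-2-oxoethyl]penta-2,4-dienoate
Conditions: LiBF4, MeCN/H2O (50:1), rt; used at once
Reagents that add atoms: water, O
Why: Mild LiBF4-assisted acetal hydrolysis frees the aldehyde without cleaving the silyl ether; immediate use limits epimerisation at C9.

**Side-chain acid branch**

Step 13
Reactants: 19 angelic acid [(2Z)-2-methylbut-2-enoic acid]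
Product: 20 (2Z)-2-methylbut-2-en-1-ol
Conditions: LiAlH4, Et2O, 0 °C; H2O work-up
Reagents that add atoms: none
Why: Hydride reduction of the acid gives the allylic alcohol with the Z geometry intact.

Step 14
Reactants: 20 (2Z)-2-methylbut-2-en-1-ol
Product: 21 [(2R,3S)-2,3-dimethyloxiran-2-yl]methanol
Conditions: Ti(OiPr)4, D-(−)-diethyl tartrate, t-BuOOH, 4 Å MS, CH2Cl2, −20 °C
Reagents that add atoms: tert-butyl hydroperoxide, CC(C)(C)OO
Why: Sharpless asymmetric epoxidation; the D-(−)-tartrate delivers oxygen to the face that gives the (2R,3S)-epoxy alcohol, and the Z alkene fixes the cis relation of CH2OH and the C3 methyl.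

Step 15
Reactants: 21 [(2R,3S)-2,3-dimethyloxiran-2-yl]methanol
Product: 22 (2S,3S)-2,3-dimethyloxirane-2-carboxylic acid
Conditions: TEMPO (cat.), PhI(OAc)2, MeCN/H2O (1:1), 0 °C → rt
Reagents that add atoms: water, O
Why: Nitroxyl-catalysed oxidation takes the primary alcohol to the acid without touching the epoxide (the C2 label changes to S only through CIP priorities).

**Union and ring closure**

Step 16
Reactants: 9 (5S)-3-(bromomethyl)-5-[(2R,3R)-3-ethenyl-3-methyloxiran-2-yl]furan-2(5H)-one; 18 methyl (2E)-2-[(1S)-1-(tert-butyldimethylsilyloxy)-2-oxoethyl]penta-2,4-dienoate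
Product: 24 methyl (2E)-2-{(1S,2R)-1-(tert-butyldimethylsilyloxy)-2-hydroxy-2-[(2S,3R)-2-[(2R,3R)-3-ethenyl-3-methyloxiran-2-yl]-4-methylidene-5-oxooxolan-3-yl]ethyl}penta-2,4-dienoate, via allylzinc bromide 23 (not isolated)
Conditions: Zn dust, THF/sat. aq NH4Cl (2:1), 0 °C → rt
Reagents that add atoms: none
Why: Zinc Barbier allylation: the allylzinc reacts through C7 on the face anti to the C6 substituent (trans lactone, 7R), and the chair transition state of this ring-locked E-type allyl unit gives the 7,8-anti alcohol (8R), matched with Felkin–Anh addition to the α-silyloxy aldehyde; C8 is therefore formed epimeric to the target on purpose and is inverted in step 17.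

Step 17
Reactants: 24 the (8R)-alcohol from step 16; 22 (2S,3S)-2,3-dimethyloxirane-2-carboxylic acid
Product: 25 methyl (2E)-2-{(1S,2S)-1-(tert-butyldimethylsilyloxy)-2-[(2S,3S)-2,3-dimethyloxirane-2-carbonyloxy]-2-[(2S,3S)-2-[(2R,3R)-3-ethenyl-3-methyloxiran-2-yl]-4-methylidene-5-oxooxolan-3-yl]ethyl}penta-2,4-dienoate
Conditions: PPh3, DIAD (betaine pre-formed), toluene, 0 °C → rt
Reagents that add atoms: none
Why: Mitsunobu esterification displaces the activated C8 oxygen by the carboxylate in an SN2 step, so the ester is installed with inversion to the required 8S configuration (the lactone C7 label becomes S only through CIP priorities).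

Step 18
Reactants: 25 the C8 epoxy ester silyl ether from step 17
Product: 26 methyl (2E)-2-{(1S,2S)-2-[(2S,3S)-2,3-dimethyloxirane-2-carbonyloxy]-1-hydroxy-2-[(2S,3R)-2-[(2R,3R)-3-ethenyl-3-methyloxiran-2-yl]-4-methylidene-5-oxooxolan-3-yl]ethyl}penta-2,4-dienoate
Conditions: HF·pyridine, excess pyridine, THF, 0 °C
Reagents that add atoms: none
Why: Buffered fluoride desilylation frees the C9 hydroxyl under weakly acidic conditions, where migration of the hindered C8 ester and epoxide opening are slow.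

Step 19
Reactants: 26 the C9 alcohol from step 18
Product: 27 methyl (2E)-2-{(1S,2S)-1-acetyloxy-2-[(2S,3S)-2,3-dimethyloxirane-2-carbonyloxy]-2-[(2S,3R)-2-[(2R,3R)-3-ethenyl-3-methyloxiran-2-yl]-4-methylidene-5-oxooxolan-3-yl]ethyl}penta-2,4-dienoate
Conditions: Ac2O, pyridine, DMAP (cat.), CH2Cl2, 0 °C
Reagents that add atoms: acetic anhydride, CC(=O)OC(C)=O
Why: Standard acetylation of the allylic secondary alcohol with retention at C9.

Step 20
Reactants: 27 the seco-triene acetate from step 19
Product: 28 target: methyl (4R,5R,6S,7R,8S,9S)-9-acetoxy-4,5-epoxy-8-[(2S,3S)-2,3-epoxy-2-methylbutanoyloxy]-12-oxo-6,12-epoxygermacra-1(10),2,11(13)-trien-14-oate with cis C1=C10 and Z C2=C3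
Conditions: RuCl2(H2IMes)(=CH-C6H4-2-OiPr) (second-generation Hoveyda–Grubbs catalyst, 20 mol %), 1,4-benzoquinone (cat.), toluene (0.5 mM), 80 °C
Reagents that add atoms: none
Why: Ring-closing metathesis joins the two monosubstituted vinyl groups (the methylene lactone and the trisubstituted enoate are unreactive acrylate-type alkenes), and the ten-membered ring that already holds the cis C10=C1 enoate and the trans-fused lactone is expected to accommodate only the Z C2=C3 alkene.

## Compound list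

1 | (2E)-3-methylpent-2-en-4-yn-1-ol | C#C/C(C)=C/CO | starting material
2 | (2E)-3-methylpenta-2,4-dien-1-ol | C=C/C(C)=C/CO | intermediate
3 | (2E)-3-methylpenta-2,4-dienal | C=C/C(C)=C/C=O | intermediate
4 | rac-(4E)-5-methylhepta-1,4,6-trien-3-ol | C=CC(O)/C=C(C)/C=C | intermediate
5 | (3S,4E)-5-methylhepta-1,4,6-trien-3-ol | C=C[C@H](O)/C=C(C)/C=C | intermediate
6 | (1S)-1-[(2R,3R)-3-ethenyl-3-methyloxiran-2-yl]prop-2-en-1-ol | C=C[C@H](O)[C@H]1O[C@]1(C)C=C | intermediate
7 | 2-(bromomethyl)prop-2-enoic acid | C=C(CBr)C(=O)O | starting material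
8 | (1S)-1-[(2R,3R)-3-ethenyl-3-methyloxiran-2-yl]prop-2-en-1-yl 2-(bromomethyl)prop-2-enoate | C=C[C@H](OC(=O)C(=C)CBr)[C@H]1O[C@]1(C)C=C | intermediate
9 | (5S)-3-(bromomethyl)-5-[(2R,3R)-3-ethenyl-3-methyloxiran-2-yl]furan-2(5H)-one | BrCC1=C[C@H](OC1=O)[C@H]2O[C@]2(C)C=C | intermediate
10 | methyl 4,4-dimethoxy-3-oxobutanoate | COC(OC)C(=O)CC(=O)OC | starting material
11 | methyl (3S)-3-hydroxy-4,4-dimethoxybutanoate | COC(OC)[C@@H](O)CC(=O)OC | intermediate
12 | methyl (3S)-3-(tert-butyldimethylsilyloxy)-4,4-dimethoxybutanoate | COC(OC)[C@@H](O[Si](C)(C)C(C)(C)C)CC(=O)OC | intermediate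
13 | acrolein (prop-2-enal) | C=CC=O | starting material
14 | lithium enolate of 12 | COC(OC)[C@@H](O[Si](C)(C)C(C)(C)C)C=C(O[Li])OC | intermediate (not isolated)
15 | methyl 2-[(1S)-1-(tert-butyldimethylsilyloxy)-2,2-dimethoxyethyl]-3-hydroxypent-4-enoate, mixture at C2 and C3 | COC(OC)[C@@H](O[Si](C)(C)C(C)(C)C)C(C(O)C=C)C(=O)OC | intermediate
16 | methanesulfonate of 15 | COC(OC)[C@@H](O[Si](C)(C)C(C)(C)C)C(C(OS(C)(=O)=O)C=C)C(=O)OC | intermediate (not isolated)
17 | methyl (2E)-2-[(1S)-1-(tert-butyldimethylsilyloxy)-2,2-dimethoxyethyl]penta-2,4-dienoate | COC(OC)[C@@H](O[Si](C)(C)C(C)(C)C)/C(C(=O)OC)=C\C=C | intermediate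
18 | methyl (2E)-2-[(1S)-1-(tert-butyldimethylsilyloxy)-2-oxoethyl]penta-2,4-dienoate | O=C[C@@H](O[Si](C)(C)C(C)(C)C)/C(C(=O)OC)=C\C=C | intermediate
19 | angelic acid, (2Z)-2-methylbut-2-enoic acid | C/C=C(C)\C(=O)O | starting material
20 | (2Z)-2-methylbut-2-en-1-ol | C/C=C(C)\CO | intermediate
21 | [(2R,3S)-2,3-dimethyloxiran-2-yl]methanol | OC[C@@]1(C)O[C@H]1C | intermediate
22 | (2S,3S)-2,3-dimethyloxirane-2-carboxylic acid | OC(=O)[C@@]1(C)O[C@H]1C | intermediate
23 | allylzinc bromide from 9 | Br[Zn]CC1=C[C@H](OC1=O)[C@H]2O[C@]2(C)C=C | intermediate (not isolated)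
24 | (8R)-alcohol; target numbering 4R,5R,6S,7R,8R,9S; 9-OTBS; vinyl ends at C2 and C3 | C=C1C(=O)O[C@H]([C@H]2O[C@]2(C)C=C)[C@H]1[C@@H](O)[C@@H](O[Si](C)(C)C(C)(C)C)/C(C(=O)OC)=C\C=C | intermediate
25 | (8S) (2S,3S)-2,3-dimethyloxirane-2-carboxylate, 9-OTBS | C=C1C(=O)O[C@H]([C@H]2O[C@]2(C)C=C)[C@H]1[C@H](OC(=O)[C@@]1(C)O[C@H]1C)[C@@H](O[Si](C)(C)C(C)(C)C)/C(C(=O)OC)=C\C=C | intermediate
26 | (8S) epoxy ester, 9-OH | C=C1C(=O)O[C@H]([C@H]2O[C@]2(C)C=C)[C@H]1[C@H](OC(=O)[C@@]1(C)O[C@H]1C)[C@@H](O)/C(C(=O)OC)=C\C=C | intermediate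
27 | seco-triene: (8S) epoxy ester, 9-OAc | C=C1C(=O)O[C@H]([C@H]2O[C@]2(C)C=C)[C@H]1[C@H](OC(=O)[C@@]1(C)O[C@H]1C)[C@@H](OC(C)=O)/C(C(=O)OC)=C\C=C | intermediate
28 | target (CNP0229507.6) | C=C1C(=O)O[C@H]2[C@H]1[C@H](OC(=O)[C@@]1(C)O[C@H]1C)[C@@H](OC(C)=O)/C(C(=O)OC)=C\C=C/[C@@]1(C)O[C@H]21 | target

## Step count and weak points

Total step count: 20. Longest linear sequence: 12 (steps 1–7, then 16–20); the aldehyde branch is 5 steps and the acid branch 3 steps before they join.

Steps most likely to fail: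

Step 20 (ten-membered diene ring closure). Ring strain, E/Z control at C2=C3 and possible interference by the methylene lactone make this the least certain step. Fallback, setting out from 24 and returning at 28: close the ring before the esters are in place, when the C8 hydroxyl is free and the substrate is less crowded. Metathesis of 24 under the step 20 conditions gives the macrocyclic hydroxy silyl ether F1. Mitsunobu esterification of F1 with 22 (PPh3, DIAD) gives the macrocyclic (8S) epoxy ester silyl ether F2. HF·pyridine then gives the macrocyclic C9 alcohol F3, and acetylation (Ac2O, pyridine, DMAP) gives 28.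

Step 17 (Mitsunobu inversion at the hindered C8). The alcohol is flanked by two branched carbons, and elimination toward C7 competes with substitution. Fallback, setting out from 24 and returning at 25: invert by oxidation and reduction, then acylate with retention. Dess–Martin periodinane with NaHCO3 in CH2Cl2 at 0 °C gives the C8 ketone F4, which is not stored because the β,γ-unsaturated ketone can isomerise. Immediate reduction with NaBH4 and CeCl3·7H2O in MeOH at −78 °C (hydride anti to the C9 silyloxy group, Felkin–Anh) gives the (8S)-alcohol F5. Yamaguchi acylation of F5 with 22 (2,4,6-trichlorobenzoyl chloride, Et3N, DMAP, toluene) gives 25.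

Step 6 (acylation with an acid that is itself an allylic bromide). The nucleophilic catalyst can attack the bromide instead of promoting acylation. Fallback, setting out from 6 and returning at 9: carry the bromide as a silyl ether through the butenolide metathesis. Esterification of 6 with 2-[(tert-butyldimethylsilyloxy)methyl]prop-2-enoic acid (DIC, DMAP) gives the silyloxymethyl acrylate F6. Metathesis as in step 7 gives the silyloxymethyl butenolide F7, and HF·pyridine gives the hydroxymethyl butenolide F8. CBr4 and PPh3 in CH2Cl2 at 0 °C then give 9.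

## Further compounds

F1 | step 20 | macrocyclic (8R)-alcohol, 9-OTBS (ring closed, esters not yet installed) | C=C1C(=O)O[C@H]2[C@H]1[C@@H](O)[C@@H](O[Si](C)(C)C(C)(C)C)/C(C(=O)OC)=C\C=C/[C@@]1(C)O[C@H]21
F2 | step 20 | macrocyclic (8S) (2S,3S)-2,3-dimethyloxirane-2-carboxylate, 9-OTBS | C=C1C(=O)O[C@H]2[C@H]1[C@H](OC(=O)[C@@]1(C)O[C@H]1C)[C@@H](O[Si](C)(C)C(C)(C)C)/C(C(=O)OC)=C\C=C/[C@@]1(C)O[C@H]21
F3 | step 20 | macrocyclic (8S) epoxy ester, 9-OH | C=C1C(=O)O[C@H]2[C@H]1[C@H](OC(=O)[C@@]1(C)O[C@H]1C)[C@@H](O)/C(C(=O)OC)=C\C=C/[C@@]1(C)O[C@H]21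
F4 | step 17 | C8 ketone from 24 | C=C1C(=O)O[C@H]([C@H]2O[C@]2(C)C=C)[C@H]1C(=O)[C@@H](O[Si](C)(C)C(C)(C)C)/C(C(=O)OC)=C\C=C
F5 | step 17 | (8S)-alcohol, C8 epimer of 24 | C=C1C(=O)O[C@H]([C@H]2O[C@]2(C)C=C)[C@H]1[C@H](O)[C@@H](O[Si](C)(C)C(C)(C)C)/C(C(=O)OC)=C\C=C
F6 | step 6 | (1S)-1-[(2R,3R)-3-ethenyl-3-methyloxiran-2-yl]prop-2-en-1-yl 2-[(tert-butyldimethylsilyloxy)methyl]prop-2-enoate | C=C[C@H](OC(=O)C(=C)CO[Si](C)(C)C(C)(C)C)[C@H]1O[C@]1(C)C=C
F7 | step 6 | (5S)-3-[(tert-butyldimethylsilyloxy)methyl]-5-[(2R,3R)-3-ethenyl-3-methyloxiran-2-yl]furan-2(5H)-one | CC(C)(C)[Si](C)(C)OCC1=C[C@H](OC1=O)[C@H]2O[C@]2(C)C=C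
F8 | step 6 | (5S)-5-[(2R,3R)-3-ethenyl-3-methyloxiran-2-yl]-3-(hydroxymethyl)furan-2(5H)-one | OCC1=C[C@H](OC1=O)[C@H]2O[C@]2(C)C=C
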